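**Retrosynthetic overview**

1. Target (2S) ⇐ 7‑O‑pivalate removal ⇐ Heck disconnection of the C5'–dienyl bond to an aryl bromide and isoprene.
2. Aryl bromide methyl ether ⇐ O‑methylation of a 2‑bromo‑6‑prenylphenol ⇐ aromatic Claisen [3,3] rearrangement of the 4'‑O‑(1,1‑dimethylallyl) ether (key C–C bond, C3'–prenyl).
3. That ether ⇐ Pd π‑allyl O‑alkylation of the 3'‑bromo‑4'‑hydroxyflavanone ⇐ ortho‑bromination of 7‑O‑pivaloyl‑(2S)‑naringenin.
4. No ring is formed in the route: the chromanone A/C rings, the B ring and the C2 (S) stereocentre are bought intact in (2S)‑naringenin and carried through under non‑epimerising conditions.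

Assumption: (2S)‑naringenin (the citrus aglycone, from naringin) is bought as the single enantiomer, and tert‑butyl (2‑methylbut‑3‑en‑2‑yl) carbonate is bought as a catalogue reagent (otherwise one extra step from 2‑methylbut‑3‑en‑2‑ol and Boc2O).

**Route**

Step 1
Reactants: 1, (2S)‑naringenin; 2, pivaloyl chloride
Product: 3, 7‑O‑pivaloyl‑(2S)‑naringenin [(2S)‑5‑hydroxy‑2‑(4‑hydroxyphenyl)‑4‑oxochroman‑7‑yl pivalate]
Conditions: PivCl (1.05 equiv), Et3N (1.1 equiv), THF, −20 → 0 °C
Reagents that add atoms: pivaloyl chloride, CC(C)(C)C(Cl)=O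
Why: Stoichiometric base‑mediated esterification goes to the 7‑OH, the most acidic phenol (pKa ≈ 7.5), because the 5‑OH is chelated to C4=O and the 4'‑OH is about 2 pK units weaker; the ester also lowers A‑ring electron density, and C2 is untouched.

Step 2
Reactants: 3, 7‑O‑pivaloyl‑(2S)‑naringenin; 4, N‑bromosuccinimide
Product: 5, (2S)‑2‑(3‑bromo‑4‑hydroxyphenyl)‑5‑hydroxy‑4‑oxochroman‑7‑yl pivalate
Conditions: NBS (1.0 equiv, slow addition), i‑Pr2NH (10 mol %), CH2Cl2, −20 → 0 °C, dark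
Reagents that add atoms: N‑bromosuccinimide, O=C1CCC(=O)N1Br
Why: In amine‑catalysed ortho‑bromination of phenols the in‑situ N‑bromoamine delivers Br ortho to the only free, non‑chelated OH by hydrogen bonding, which should outrun uncatalysed SEAr on the acyl‑deactivated A ring; one equivalent of NBS limits dibromination and C2 is not involved.

Step 3
Reactants: 5, 3'‑bromo phenol; 6, tert‑butyl (2‑methylbut‑3‑en‑2‑yl) carbonate
Product: 7, (2S)‑2‑{3‑bromo‑4‑[(2‑methylbut‑3‑en‑2‑yl)oxy]phenyl}‑5‑hydroxy‑4‑oxochroman‑7‑yl pivalate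
Conditions: Pd(PPh3)4 (3 mol %), 6 (1.5 equiv), 4 Å MS, THF, 0 °C
Reagents that add atoms: tert‑butyl (2‑methylbut‑3‑en‑2‑yl) carbonate, C=CC(C)(C)OC(=O)OC(C)(C)C
Why: In this Tsuji–Trost O‑allylation the 1,1‑dimethyl‑π‑allyl‑Pd is captured kinetically by the phenoxide at the substituted terminus to give the tertiary ether, with no added base; the aryl bromide does not add to Pd(PPh3)4 at 0 °C, the chelated 5‑OH does not react, and C2 is preserved.

Step 4
Reactants: 7, aryl 1,1‑dimethylallyl ether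
Product: 8, (2S)‑2‑[3‑bromo‑4‑hydroxy‑5‑(3‑methylbut‑2‑en‑1‑yl)phenyl]‑5‑hydroxy‑4‑oxochroman‑7‑yl pivalate
Conditions: PhMe, 120 °C, sealed tube, 8 h
Reagents that add atoms: none
Why: The aromatic Claisen [3,3] rearrangement delivers the CH2 terminus to the only free ortho carbon (the other ortho carries Br, para carries the chromanone) and tautomerisation gives the prenyl phenol; neutral thermal conditions do not open the chromanone, so C2 stays S.

Step 5
Reactants: 8, bromo‑prenyl phenol; 9, methanol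
Product: 10, (2S)‑2‑[3‑bromo‑4‑methoxy‑5‑(3‑methylbut‑2‑en‑1‑yl)phenyl]‑5‑hydroxy‑4‑oxochroman‑7‑yl pivalate
Conditions: MeOH (3 equiv), PPh3, DIAD, THF, 0 °C → rt
Reagents that add atoms: methanol, CO
Why: In this Mitsunobu etherification the acidic o‑bromophenol is the pronucleophile and the chelated 5‑OH is inert; the neutral conditions avoid the free 4'‑phenoxide/quinone‑methide ring opening that would racemise C2.

Step 6
Reactants: 10, aryl bromide; 11, isoprene
Product: 12, (2S)‑5‑hydroxy‑2‑{4‑methoxy‑3‑[(1E)‑3‑methylbuta‑1,3‑dien‑1‑yl]‑5‑(3‑methylbut‑2‑en‑1‑yl)phenyl}‑4‑oxochroman‑7‑yl pivalate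
Conditions: Pd2(dba)3 (2.5 mol %), [HP(t‑Bu)3]BF4 (10 mol %), Cy2NMe (1.5 equiv), isoprene (10 equiv), 1,4‑dioxane, 60 °C, sealed tube
Reagents that add atoms: isoprene, C=CC(C)=C
Why: In this Mizoroki–Heck reaction Ar–Pd adds to the unsubstituted vinyl terminus of isoprene and β‑hydride elimination of a benzylic H gives the conjugated (E)‑diene; the ortho group is OMe so no heteroannulation can occur, the prenyl alkene is unreactive, and the hindered amine at 60 °C spares C2.

Step 7
Reactants: 12, 7‑O‑pivaloyl diene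
Product: 13, target, (2S)‑5,7‑dihydroxy‑2‑{4‑methoxy‑3‑[(1E)‑3‑methylbuta‑1,3‑dien‑1‑yl]‑5‑(3‑methylbut‑2‑en‑1‑yl)phenyl}chroman‑4‑one
Conditions: K2CO3 (2 equiv), MeOH, 0 °C → rt, 1–2 h; AcOH quench
Reagents that add atoms: none
Why: Methanolysis (transesterification) of the activated phenolic pivalate is fast because the leaving phenoxide is para to the C4 carbonyl; the liberated 7‑phenoxide and the 4'‑OMe both disfavour retro‑oxa‑Michael opening, so C2 stays S, and the diene and prenyl groups are base‑stable.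

**Compound list**

1 | (2S)‑naringenin | Oc1ccc([C@@H]2CC(=O)c3c(O)cc(O)cc3O2)cc1 | starting material
2 | pivaloyl chloride | CC(C)(C)C(Cl)=O | starting material
3 | (2S)‑5‑hydroxy‑2‑(4‑hydroxyphenyl)‑4‑oxochroman‑7‑yl pivalate | Oc1ccc([C@@H]2CC(=O)c3c(O)cc(OC(=O)C(C)(C)C)cc3O2)cc1 | intermediate
4 | N‑bromosuccinimide | O=C1CCC(=O)N1Br | starting material
5 | (2S)‑2‑(3‑bromo‑4‑hydroxyphenyl)‑5‑hydroxy‑4‑oxochroman‑7‑yl pivalate | Oc1ccc([C@@H]2CC(=O)c3c(O)cc(OC(=O)C(C)(C)C)cc3O2)cc1Br | intermediate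
6 | tert‑butyl (2‑methylbut‑3‑en‑2‑yl) carbonate | C=CC(C)(C)OC(=O)OC(C)(C)C | starting material
7 | (2S)‑2‑{3‑bromo‑4‑[(2‑methylbut‑3‑en‑2‑yl)oxy]phenyl}‑5‑hydroxy‑4‑oxochroman‑7‑yl pivalate | C=CC(C)(C)Oc1ccc([C@@H]2CC(=O)c3c(O)cc(OC(=O)C(C)(C)C)cc3O2)cc1Br | intermediate
8 | (2S)‑2‑[3‑bromo‑4‑hydroxy‑5‑(3‑methylbut‑2‑en‑1‑yl)phenyl]‑5‑hydroxy‑4‑oxochroman‑7‑yl pivalate | CC(C)=CCc1cc([C@@H]2CC(=O)c3c(O)cc(OC(=O)C(C)(C)C)cc3O2)cc(Br)c1O | intermediate
9 | methanol | CO | starting material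
10 | (2S)‑2‑[3‑bromo‑4‑methoxy‑5‑(3‑methylbut‑2‑en‑1‑yl)phenyl]‑5‑hydroxy‑4‑oxochroman‑7‑yl pivalate | CC(C)=CCc1cc([C@@H]2CC(=O)c3c(O)cc(OC(=O)C(C)(C)C)cc3O2)cc(Br)c1OC | intermediate
11 | isoprene | C=CC(C)=C | starting material
12 | (2S)‑5‑hydroxy‑2‑{4‑methoxy‑3‑[(1E)‑3‑methylbuta‑1,3‑dien‑1‑yl]‑5‑(3‑methylbut‑2‑en‑1‑yl)phenyl}‑4‑oxochroman‑7‑yl pivalate | C=C(C)/C=C/c1cc([C@@H]2CC(=O)c3c(O)cc(OC(=O)C(C)(C)C)cc3O2)cc(CC=C(C)C)c1OC | intermediate
13 | (2S)‑5,7‑dihydroxy‑2‑{4‑methoxy‑3‑[(1E)‑3‑methylbuta‑1,3‑dien‑1‑yl]‑5‑(3‑methylbut‑2‑en‑1‑yl)phenyl}chroman‑4‑one (EANPDB:LEGU_00067) | C=C(C)/C=C/c1cc([C@@H]2CC(=O)c3c(O)cc(O)cc3O2)cc(CC=C(C)C)c1OC | target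

**Totals**

Total step count: 7. Longest linear sequence: 7 steps, from (2S)‑naringenin.

**Three steps most likely to fail**

1. Step 2, B‑ring versus A‑ring bromination and mono‑ versus dibromination. The A ring still carries a free 5‑OH and could compete. Fallback: drop the halogenation/Heck approach. Run the Pd O‑(1,1‑dimethylallyl)ation/Claisen sequence twice on 3 to give the symmetric 3',5'‑diprenyl phenol and O‑methylate it. Then convert one of the two equivalent prenyl groups into the diene by Schenck ene photo‑oxygenation (1O2), PPh3 reduction and dehydration, run to partial conversion with recycling.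

2. Steps 3/4, tertiary ether formation on the hindered, acidic o‑bromophenol. The ether could isomerise to the linear prenyl ether or lose isoprene on heating. Fallback: build the same ether without π‑allyl chemistry, by Cu‑catalysed O‑alkylation with a 2‑methylbut‑3‑yn‑2‑yl carbonate followed by Lindlar semihydrogenation, then the same Claisen rearrangement.

3. Step 6, Heck with isoprene. Risks are regioisomeric or double arylation, diene oligomerisation and slow erosion of C2 under amine and heat. Fallback: form the diene by elimination instead. Heck‑couple 10 with 2‑methylbut‑3‑en‑2‑ol to the (E)‑tertiary allylic alcohol, then dehydrate with Burgess reagent before removing the pivalate.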